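**Retrosynthetic overview**
1. Target 30 ⇐ acyclic seco-aldehyde 26. One chromium-mediated operation forms the C6–C7 bond (ten-membered carbocycle), and the resulting C6 alkoxide closes the cis-fused α-methylene-γ-lactone. Both rings and C6/C7 appear together in the last step; the C8 protecting group falls off in the quench.
2. 26 ⇐ 22 by desilylation, cross-metathesis of the C7 vinyl group with methyl 2-(bromomethyl)acrylate, and allylic oxidation at C6.
3. 22 ⇐ aldehyde 19 + Z-alkenyl iodide 7 by asymmetric Nozaki–Hiyama–Kishi coupling (C3–C4 bond, C3 stereocentre, 4Z alkene), then acetylation.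
4. 19 ⇐ Z-enal 12 by Brown γ-alkoxyallylboration (C8–C9 bond, syn C8/C9, the two oxygens differentiated) and Yamaguchi esterification with epoxy acid 3. Enal 12 comes from a Still–Gennari olefination (1(10)Z alkene).
5. Ring order: epoxide first (Sharpless epoxidation, step 1); carbocycle and lactone together (step 17).

Assumption: the SMILES is read as 3S,6S,7R,8S,9S with both ring alkenes Z and a (2S,3R) cis-dimethyl epoxy ester; C1–C13 in the text follow germacranolide numbering (C6 lactone O–CH, C7 ring fusion, C8 OH, C9 O-ester, C10(Me)=C1, C3 OAc, C4(Me)=C5, C12 C=O, C13 =CH2); THP ethers are carried as both epimers at the acetal carbon.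

**Route**

Step 1
Reactants: 1 (E)-2-methylbut-2-en-1-ol
Product: 2 [(2R,3R)-2,3-dimethyloxiran-2-yl]methanol
Conditions: Ti(OiPr)4 (10 mol %), D-(−)-diethyl tartrate (12 mol %), t-BuOOH, 4 Å MS, CH2Cl2, −20 °C
Reagents that add atoms: tert-butyl hydroperoxide, CC(C)(C)OO
Why: Sharpless asymmetric epoxidation of an E-allylic alcohol, in which the titanium–D-tartrate catalyst delivers oxygen to one alkene face and so sets both epoxide carbons (2R,3R, methyl groups cis).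

Step 2
Reactants: 2 [(2R,3R)-2,3-dimethyloxiran-2-yl]methanol
Product: 3 (2S,3R)-2,3-dimethyloxirane-2-carboxylic acid
Conditions: RuCl3 (2 mol %), NaIO4, MeCN/EtOAc/H2O, 0 to 25 °C
Reagents that add atoms: water, O
Why: Catalytic ruthenium tetroxide oxidation takes the primary alcohol to the acid through the aldehyde hydrate without touching the epoxide, so both stereocentres are kept (C2 becomes 2S only through the priority change).

Step 3
Reactants: 4 but-2-yn-1-ol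
Product: 6 (Z)-3-iodobut-2-en-1-ol, via cyclic alkenylalanate 5 (not isolated)
Conditions: NaAlH2(OCH2CH2OCH3)2, THF, 0 to 25 °C; then I2, −78 to 0 °C
Reagents that add atoms: iodine, II
Why: Hydroxyl-directed trans-hydroalumination of the propargylic alcohol puts aluminium on C3 cis to the CH2O group, and iododealumination with retention gives the Z-alkenyl iodide.

Step 4
Reactants: 6 (Z)-3-iodobut-2-en-1-ol
Product: 7 tert-butyl{[(2Z)-3-iodobut-2-en-1-yl]oxy}dimethylsilane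
Conditions: TBSCl, imidazole, CH2Cl2, 0 to 25 °C
Reagents that add atoms: tert-butyldimethylsilyl chloride, CC(C)(C)[Si](C)(C)Cl
Why: Imidazole-promoted silyl ether formation masks the future C6 hydroxyl until it is needed for oxidation.

Step 5
Reactants: 8 3-[(tert-butyldimethylsilyl)oxy]propanal; 9 methyl 2-[bis(2,2,2-trifluoroethoxy)phosphoryl]propanoate
Product: 10 methyl (Z)-5-[(tert-butyldimethylsilyl)oxy]-2-methylpent-2-enoate
Conditions: KN(SiMe3)2, 18-crown-6, THF, −78 °C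
Reagents that add atoms: none
Why: Still–Gennari Horner–Wadsworth–Emmons olefination, in which the trifluoroethyl phosphonate under dissociating conditions gives the kinetic Z-trisubstituted enoate (ester cis to the chain), the future 1(10)Z alkene.

Step 6
Reactants: 10 methyl (Z)-5-[(tert-butyldimethylsilyl)oxy]-2-methylpent-2-enoate
Product: 11 (Z)-5-[(tert-butyldimethylsilyl)oxy]-2-methylpent-2-en-1-ol
Conditions: i-Bu2AlH (2.2 equiv), CH2Cl2, −78 °C
Reagents that add atoms: none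
Why: Hydride 1,2-reduction of the enoate gives the allylic alcohol with the Z geometry retained.

Step 7
Reactants: 11 (Z)-5-[(tert-butyldimethylsilyl)oxy]-2-methylpent-2-en-1-ol
Product: 12 (Z)-5-[(tert-butyldimethylsilyl)oxy]-2-methylpent-2-enal
Conditions: Dess–Martin periodinane, NaHCO3, CH2Cl2, 0 °C
Reagents that add atoms: none
Why: Buffered Dess–Martin oxidation gives the configurationally labile Z-enal without Z to E isomerisation; it is used at once.

Step 8
Reactants: 12 (Z)-5-[(tert-butyldimethylsilyl)oxy]-2-methylpent-2-enal; 13 2-(allyloxy)tetrahydro-2H-pyran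
Product: 15 (3S,4S,5Z)-8-[(tert-butyldimethylsilyl)oxy]-5-methyl-3-(tetrahydro-2H-pyran-2-yloxy)octa-1,5-dien-4-ol, via alkoxyallylborane 14 (not isolated)
Conditions: s-BuLi, THF, −78 °C; (+)-Ipc2BOMe; BF3·OEt2; then 12, −78 °C; NaOH, H2O2, 0 to 25 °C
Reagents that add atoms: none
Why: Brown γ-alkoxyallylboration, in which the Z-alkoxyallylborane reacts through a chair transition state to give the syn 1,2-diol monoether and the isopinocampheyl groups direct attack to the Re face of the aldehyde, setting C9 (4S) and C8 (3S) with the two oxygens differentiated.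

Step 9
Reactants: 15 (3S,4S,5Z)-8-[(tert-butyldimethylsilyl)oxy]-5-methyl-3-(tetrahydro-2H-pyran-2-yloxy)octa-1,5-dien-4-ol; 3 (2S,3R)-2,3-dimethyloxirane-2-carboxylic acid
Product: 17 (3S,4S,5Z)-8-[(tert-butyldimethylsilyl)oxy]-5-methyl-3-(tetrahydro-2H-pyran-2-yloxy)octa-1,5-dien-4-yl (2S,3R)-2,3-dimethyloxirane-2-carboxylate, via mixed anhydride 16 (not isolated)
Conditions: 2,4,6-trichlorobenzoyl chloride, Et3N, THF, 25 °C; then 15, DMAP, toluene, 25 °C
Reagents that add atoms: none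
Why: Yamaguchi esterification through the mixed anhydride acylates the hindered secondary allylic alcohol with retention at C9 and without touching the epoxide.

Step 10
Reactants: 17 (3S,4S,5Z)-8-[(tert-butyldimethylsilyl)oxy]-5-methyl-3-(tetrahydro-2H-pyran-2-yloxy)octa-1,5-dien-4-yl (2S,3R)-2,3-dimethyloxirane-2-carboxylate
Product: 18 (3S,4S,5Z)-8-hydroxy-5-methyl-3-(tetrahydro-2H-pyran-2-yloxy)octa-1,5-dien-4-yl (2S,3R)-2,3-dimethyloxirane-2-carboxylate
Conditions: Bu4NF, AcOH (1:1), THF, 0 to 25 °C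
Reagents that add atoms: none
Why: Buffered fluoride desilylation frees the primary alcohol while the ester, epoxide and THP acetal stay intact.

Step 11
Reactants: 18 (3S,4S,5Z)-8-hydroxy-5-methyl-3-(tetrahydro-2H-pyran-2-yloxy)octa-1,5-dien-4-yl (2S,3R)-2,3-dimethyloxirane-2-carboxylate
Product: 19 (3S,4S,5Z)-5-methyl-8-oxo-3-(tetrahydro-2H-pyran-2-yloxy)octa-1,5-dien-4-yl (2S,3R)-2,3-dimethyloxirane-2-carboxylate
Conditions: Dess–Martin periodinane, NaHCO3, CH2Cl2, 0 °C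
Reagents that add atoms: none
Why: Buffered Dess–Martin oxidation gives the β,γ-unsaturated aldehyde without moving the alkene into conjugation; it is used crude.

Step 12
Reactants: 19 (3S,4S,5Z)-5-methyl-8-oxo-3-(tetrahydro-2H-pyran-2-yloxy)octa-1,5-dien-4-yl (2S,3R)-2,3-dimethyloxirane-2-carboxylate; 7 tert-butyl{[(2Z)-3-iodobut-2-en-1-yl]oxy}dimethylsilane
Product: 21 (3S,4S,5Z,8S,9Z)-11-[(tert-butyldimethylsilyl)oxy]-8-hydroxy-5,9-dimethyl-3-(tetrahydro-2H-pyran-2-yloxy)undeca-1,5,9-trien-4-yl (2S,3R)-2,3-dimethyloxirane-2-carboxylate, via alkenylchromium 20 (not isolated)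
Conditions: CrCl2 (4 equiv), NiCl2 (2 mol %), chiral oxazoline–sulfonamide ligand (Kishi type), Et3N, THF, 25 °C
Reagents that add atoms: none
Why: Asymmetric Nozaki–Hiyama–Kishi coupling, in which nickel activates the alkenyl iodide with retention of the Z geometry, the alkenylchromium adds only to the aldehyde, and the chiral ligand on chromium sets C3 (8S; ligand enantiomer chosen for this sense).

Step 13
Reactants: 21 (3S,4S,5Z,8S,9Z)-11-[(tert-butyldimethylsilyl)oxy]-8-hydroxy-5,9-dimethyl-3-(tetrahydro-2H-pyran-2-yloxy)undeca-1,5,9-trien-4-yl (2S,3R)-2,3-dimethyloxirane-2-carboxylate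
Product: 22 (3S,4S,5Z,8S,9Z)-8-acetoxy-11-[(tert-butyldimethylsilyl)oxy]-5,9-dimethyl-3-(tetrahydro-2H-pyran-2-yloxy)undeca-1,5,9-trien-4-yl (2S,3R)-2,3-dimethyloxirane-2-carboxylate
Conditions: Ac2O, pyridine, DMAP (cat.), CH2Cl2, 0 to 25 °C
Reagents that add atoms: acetic anhydride, CC(=O)OC(C)=O
Why: DMAP-catalysed acetylation of the only free hydroxyl installs the C3 acetate with retention.

Step 14
Reactants: 22 (3S,4S,5Z,8S,9Z)-8-acetoxy-11-[(tert-butyldimethylsilyl)oxy]-5,9-dimethyl-3-(tetrahydro-2H-pyran-2-yloxy)undeca-1,5,9-trien-4-yl (2S,3R)-2,3-dimethyloxirane-2-carboxylate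
Product: 23 (3S,4S,5Z,8S,9Z)-8-acetoxy-11-hydroxy-5,9-dimethyl-3-(tetrahydro-2H-pyran-2-yloxy)undeca-1,5,9-trien-4-yl (2S,3R)-2,3-dimethyloxirane-2-carboxylate
Conditions: Bu4NF, AcOH (1:1), THF, 0 °C
Reagents that add atoms: none
Why: Buffered fluoride desilylation frees the C6 hydroxyl before the allylic bromide is introduced, and the acetic acid suppresses acetate migration from O3 to O6.

Step 15
Reactants: 23 (3S,4S,5Z,8S,9Z)-8-acetoxy-11-hydroxy-5,9-dimethyl-3-(tetrahydro-2H-pyran-2-yloxy)undeca-1,5,9-trien-4-yl (2S,3R)-2,3-dimethyloxirane-2-carboxylate; 24 methyl 2-(bromomethyl)acrylate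
Product: 25 methyl (2Z,4S,5S,6Z,9S,10Z)-9-acetoxy-2-(bromomethyl)-5-{[(2S,3R)-2,3-dimethyloxirane-2-carbonyl]oxy}-12-hydroxy-6,10-dimethyl-4-(tetrahydro-2H-pyran-2-yloxy)dodeca-2,6,10-trienoate
Conditions: 24 (5 equiv), second-generation Hoveyda–Grubbs catalyst RuCl2(=CH-C6H4-2-OiPr)(H2IMes) (10 mol %), CH2Cl2, 40 °C
Reagents that add atoms: none
Why: Olefin cross-metathesis engages only the monosubstituted alkene (the trisubstituted alkenes are inert) and gives the thermodynamic isomer with the C8 chain cis to CH2Br and trans to the ester.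

Step 16
Reactants: 25 methyl (2Z,4S,5S,6Z,9S,10Z)-9-acetoxy-2-(bromomethyl)-5-{[(2S,3R)-2,3-dimethyloxirane-2-carbonyl]oxy}-12-hydroxy-6,10-dimethyl-4-(tetrahydro-2H-pyran-2-yloxy)dodeca-2,6,10-trienoate
Product: 26 methyl (2Z,4S,5S,6Z,9S,10Z)-9-acetoxy-2-(bromomethyl)-5-{[(2S,3R)-2,3-dimethyloxirane-2-carbonyl]oxy}-6,10-dimethyl-12-oxo-4-(tetrahydro-2H-pyran-2-yloxy)dodeca-2,6,10-trienoate
Conditions: MnO2, CH2Cl2, 25 °C
Reagents that add atoms: none
Why: MnO2 oxidises only the primary allylic alcohol and keeps the Z geometry of the enal, leaving the allylic bromide untouched.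

Step 17
Reactants: 26 methyl (2Z,4S,5S,6Z,9S,10Z)-9-acetoxy-2-(bromomethyl)-5-{[(2S,3R)-2,3-dimethyloxirane-2-carbonyl]oxy}-6,10-dimethyl-12-oxo-4-(tetrahydro-2H-pyran-2-yloxy)dodeca-2,6,10-trienoate
Product: 30 (3aR,4S,5S,6Z,9S,10Z,11aS)-9-acetoxy-4-hydroxy-6,10-dimethyl-3-methylidene-2-oxo-2,3,3a,4,5,8,9,11a-octahydrocyclodeca[b]furan-5-yl (2S,3R)-2,3-dimethyloxirane-2-carboxylate, via allylchromium 27 (not isolated), via chromium alkoxide 28 (not isolated), via THP ether 29 (not isolated)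
Conditions: CrCl2 (10 equiv), THF, 0.002 M, slow addition, 25 °C; then concentrate, MeOH, p-TsOH·H2O (cat.), 25 °C
Reagents that add atoms: none
Why: Intramolecular Nozaki–Hiyama (chromium Barbier) 2-(alkoxycarbonyl)allylation, in which the allylchromium adds through C7 to the C6 aldehyde in a closed chair transition state (C8 cis to CH2Cr gives the syn adduct, and chelation of chromium by the C8 THP oxygen directs the aldehyde to the C7 face syn to O8), closing the ten-membered ring and setting C6 (S) and C7 (R), after which the chromium alkoxide lactonises onto the methyl ester to close the cis-fused α-methylene-γ-lactone in the same flask and acidic methanol removes the THP group.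

**Compound list**

1 | (E)-2-methylbut-2-en-1-ol (tiglyl alcohol) | C/C=C(\C)CO | starting material
2 | [(2R,3R)-2,3-dimethyloxiran-2-yl]methanol | OC[C@@]1(C)O[C@@H]1C | intermediate
3 | (2S,3R)-2,3-dimethyloxirane-2-carboxylic acid | OC(=O)[C@@]1(C)O[C@@H]1C | intermediate
4 | but-2-yn-1-ol | CC#CCO | starting material
5 | sodium cyclic alkenylalanate, 2,2-bis(2-methoxyethoxy)-3-methyl-2,5-dihydro-1,2-oxaaluminol-2-uide (not isolated) | [Na+].CC1=CCO[Al-]1(OCCOC)OCCOC | intermediate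
6 | (Z)-3-iodobut-2-en-1-ol | C/C(I)=C/CO | intermediate
7 | tert-butyl{[(2Z)-3-iodobut-2-en-1-yl]oxy}dimethylsilane | C/C(I)=C/CO[Si](C)(C)C(C)(C)C | intermediate
8 | 3-[(tert-butyldimethylsilyl)oxy]propanal | O=CCCO[Si](C)(C)C(C)(C)C | starting material
9 | methyl 2-[bis(2,2,2-trifluoroethoxy)phosphoryl]propanoate | COC(=O)C(C)P(=O)(OCC(F)(F)F)OCC(F)(F)F | starting material
10 | methyl (Z)-5-[(tert-butyldimethylsilyl)oxy]-2-methylpent-2-enoate | COC(=O)/C(C)=C\CCO[Si](C)(C)C(C)(C)C | intermediate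
11 | (Z)-5-[(tert-butyldimethylsilyl)oxy]-2-methylpent-2-en-1-ol | OC/C(C)=C\CCO[Si](C)(C)C(C)(C)C | intermediate
12 | (Z)-5-[(tert-butyldimethylsilyl)oxy]-2-methylpent-2-enal | O=C/C(C)=C\CCO[Si](C)(C)C(C)(C)C | intermediate
13 | 2-(allyloxy)tetrahydro-2H-pyran (racemic) | C=CCOC1CCCCO1 | starting material
14 | B-[(Z)-3-(tetrahydro-2H-pyran-2-yloxy)prop-2-en-1-yl]diisopinocampheylborane from (+)-Ipc2BOMe (not isolated) | C(/C=C\OC1CCCCO1)B([C@H]1C[C@H]2C[C@@H]([C@@H]1C)C2(C)C)[C@H]1C[C@H]2C[C@@H]([C@@H]1C)C2(C)C | intermediate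
15 | (3S,4S,5Z)-8-[(tert-butyldimethylsilyl)oxy]-5-methyl-3-(tetrahydro-2H-pyran-2-yloxy)octa-1,5-dien-4-ol (both THP epimers) | CC(C)(C)[Si](C)(C)OCC/C=C(/C)[C@H](O)[C@@H](OC1CCCCO1)C=C | intermediate
16 | (2S,3R)-2,3-dimethyloxirane-2-carboxylic 2,4,6-trichlorobenzoic anhydride (not isolated) | O=C(OC(=O)[C@@]1(C)O[C@@H]1C)c1c(Cl)cc(Cl)cc1Cl | intermediate
17 | (3S,4S,5Z)-8-[(tert-butyldimethylsilyl)oxy]-5-methyl-3-(tetrahydro-2H-pyran-2-yloxy)octa-1,5-dien-4-yl (2S,3R)-2,3-dimethyloxirane-2-carboxylate | CC(C)(C)[Si](C)(C)OCC/C=C(/C)[C@H](OC(=O)[C@@]1(C)O[C@@H]1C)[C@@H](OC1CCCCO1)C=C | intermediate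
18 | (3S,4S,5Z)-8-hydroxy-5-methyl-3-(tetrahydro-2H-pyran-2-yloxy)octa-1,5-dien-4-yl (2S,3R)-2,3-dimethyloxirane-2-carboxylate | OCC/C=C(/C)[C@H](OC(=O)[C@@]1(C)O[C@@H]1C)[C@@H](OC1CCCCO1)C=C | intermediate
19 | (3S,4S,5Z)-5-methyl-8-oxo-3-(tetrahydro-2H-pyran-2-yloxy)octa-1,5-dien-4-yl (2S,3R)-2,3-dimethyloxirane-2-carboxylate | O=CC/C=C(/C)[C@H](OC(=O)[C@@]1(C)O[C@@H]1C)[C@@H](OC1CCCCO1)C=C | intermediate
20 | {(2Z)-4-[(tert-butyldimethylsilyl)oxy]but-2-en-2-yl}chromium dichloride, trivalent chromium (not isolated) | C/C([Cr](Cl)Cl)=C/CO[Si](C)(C)C(C)(C)C | intermediate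
21 | (3S,4S,5Z,8S,9Z)-11-[(tert-butyldimethylsilyl)oxy]-8-hydroxy-5,9-dimethyl-3-(tetrahydro-2H-pyran-2-yloxy)undeca-1,5,9-trien-4-yl (2S,3R)-2,3-dimethyloxirane-2-carboxylate | CC(C)(C)[Si](C)(C)OC/C=C(/C)[C@@H](O)C/C=C(/C)[C@H](OC(=O)[C@@]1(C)O[C@@H]1C)[C@@H](OC1CCCCO1)C=C | intermediate
22 | (3S,4S,5Z,8S,9Z)-8-acetoxy-11-[(tert-butyldimethylsilyl)oxy]-5,9-dimethyl-3-(tetrahydro-2H-pyran-2-yloxy)undeca-1,5,9-trien-4-yl (2S,3R)-2,3-dimethyloxirane-2-carboxylate | CC(C)(C)[Si](C)(C)OC/C=C(/C)[C@@H](OC(C)=O)C/C=C(/C)[C@H](OC(=O)[C@@]1(C)O[C@@H]1C)[C@@H](OC1CCCCO1)C=C | intermediate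
23 | (3S,4S,5Z,8S,9Z)-8-acetoxy-11-hydroxy-5,9-dimethyl-3-(tetrahydro-2H-pyran-2-yloxy)undeca-1,5,9-trien-4-yl (2S,3R)-2,3-dimethyloxirane-2-carboxylate | OC/C=C(/C)[C@@H](OC(C)=O)C/C=C(/C)[C@H](OC(=O)[C@@]1(C)O[C@@H]1C)[C@@H](OC1CCCCO1)C=C | intermediate
24 | methyl 2-(bromomethyl)acrylate | C=C(CBr)C(=O)OC | starting material
25 | methyl (2Z,4S,5S,6Z,9S,10Z)-9-acetoxy-2-(bromomethyl)-5-{[(2S,3R)-2,3-dimethyloxirane-2-carbonyl]oxy}-12-hydroxy-6,10-dimethyl-4-(tetrahydro-2H-pyran-2-yloxy)dodeca-2,6,10-trienoate | OC/C=C(/C)[C@@H](OC(C)=O)C/C=C(/C)[C@H](OC(=O)[C@@]1(C)O[C@@H]1C)[C@@H](OC1CCCCO1)/C=C(\CBr)C(=O)OC | intermediate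
26 | methyl (2Z,4S,5S,6Z,9S,10Z)-9-acetoxy-2-(bromomethyl)-5-{[(2S,3R)-2,3-dimethyloxirane-2-carbonyl]oxy}-6,10-dimethyl-12-oxo-4-(tetrahydro-2H-pyran-2-yloxy)dodeca-2,6,10-trienoate | O=C/C=C(/C)[C@@H](OC(C)=O)C/C=C(/C)[C@H](OC(=O)[C@@]1(C)O[C@@H]1C)[C@@H](OC1CCCCO1)/C=C(\CBr)C(=O)OC | intermediate
27 | allylchromium dichloride from 26, CrCl2 in place of Br on C13 (not isolated) | O=C/C=C(/C)[C@@H](OC(C)=O)C/C=C(/C)[C@H](OC(=O)[C@@]1(C)O[C@@H]1C)[C@@H](OC1CCCCO1)/C=C(\C[Cr](Cl)Cl)C(=O)OC | intermediate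
28 | ten-membered-ring chromium alkoxide, C6–O–CrCl2 with the C12 methyl ester still open (not isolated) | Cl[Cr](Cl)O[C@H]1/C=C(/C)[C@@H](OC(C)=O)C/C=C(/C)[C@H](OC(=O)[C@@]2(C)O[C@@H]2C)[C@@H](OC2CCCCO2)[C@H]1C(=C)C(=O)OC | intermediate
29 | 8-O-(tetrahydro-2H-pyran-2-yl) ether of 30 (not isolated) | C=C1C(=O)O[C@H]2/C=C(/C)[C@@H](OC(C)=O)C/C=C(/C)[C@H](OC(=O)[C@@]3(C)O[C@@H]3C)[C@@H](OC3CCCCO3)[C@@H]12 | intermediate
30 | (3aR,4S,5S,6Z,9S,10Z,11aS)-9-acetoxy-4-hydroxy-6,10-dimethyl-3-methylidene-2-oxo-2,3,3a,4,5,8,9,11a-octahydrocyclodeca[b]furan-5-yl (2S,3R)-2,3-dimethyloxirane-2-carboxylate (CNP0137407.7) | C=C1C(=O)O[C@H]2/C=C(/C)[C@@H](OC(C)=O)C/C=C(/C)[C@H](OC(=O)[C@@]3(C)O[C@@H]3C)[C@@H](O)[C@@H]12 | target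

**Totals and risks**

Total step count: 17. Longest linear sequence: 13 steps (8 to 30, steps 5–17).

The three steps most likely to fail:

Step 17 (ring closure). Oligomerisation, 1,4-elimination of the C8 alkoxy group from the allylchromium, or the wrong face at C7 would each ruin the last step. The fallback builds the lactone first and closes the carbocycle at another bond; it sets out from 17 and comes back at 29. Cross-metathesis of 17 with 24 gives bromo ester F1. CrCl2 without nickel (so the alkenyl iodide is untouched) couples F1 with (Z)-3-iodobut-2-enal F2 (from 6 with MnO2) in an intermolecular Barbier allylation–lactonisation to cis-lactone F3. Buffered Bu4NF gives alcohol F4, and Dess–Martin oxidation gives aldehyde F5. An intramolecular Nozaki–Hiyama–Kishi alkenyl iodide–aldehyde coupling (CrCl2, NiCl2 cat., high dilution) then closes the ten-membered ring at C3–C4 to macrocyclic alcohol F6. Acetylation gives 29, and the acidic methanol stage of step 17 gives 30.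

Step 15 (cross-metathesis). A hindered allylic ether and a 1,1-disubstituted acrylate may couple poorly.

Step 12 (asymmetric alkenylation). The sense and level of ligand control for this trisubstituted Z-alkenyl iodide are not established, and the aldehyde can isomerise. The fallback sets C3 by reagent-controlled reduction; it sets out from 19 (with 7) and comes back at 21. A ligand-free Nozaki–Hiyama–Kishi coupling gives the C3-epimer mixture F7. Dess–Martin oxidation gives enone F8. Corey–Bakshi–Shibata reduction ((R)-2-methyl-oxazaborolidine, catecholborane, toluene, −78 °C; the alkenyl side acts as the large group) gives 21.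

Further compounds
F1 | step 17 | methyl (2Z,4S,5S,6Z)-2-(bromomethyl)-9-[(tert-butyldimethylsilyl)oxy]-5-{[(2S,3R)-2,3-dimethyloxirane-2-carbonyl]oxy}-6-methyl-4-(tetrahydro-2H-pyran-2-yloxy)nona-2,6-dienoate | CC(C)(C)[Si](C)(C)OCC/C=C(/C)[C@H](OC(=O)[C@@]1(C)O[C@@H]1C)[C@@H](OC1CCCCO1)/C=C(\CBr)C(=O)OC
F2 | step 17 | (Z)-3-iodobut-2-enal | C/C(I)=C/C=O
F3 | step 17 | cis-α-methylene-γ-butyrolactone with the (Z)-2-iodoprop-1-enyl group on C6 and the silyl-protected C8–C3 chain on C7 (C6 to C9 as in 30) | C=C1C(=O)O[C@@H](/C=C(/C)I)[C@H]1[C@H](OC1CCCCO1)[C@@H](OC(=O)[C@@]1(C)O[C@@H]1C)/C(C)=C\CCO[Si](C)(C)C(C)(C)C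
F4 | step 17 | primary alcohol from F3 | C=C1C(=O)O[C@@H](/C=C(/C)I)[C@H]1[C@H](OC1CCCCO1)[C@@H](OC(=O)[C@@]1(C)O[C@@H]1C)/C(C)=C\CCO
F5 | step 17 | aldehyde from F4 | C=C1C(=O)O[C@@H](/C=C(/C)I)[C@H]1[C@H](OC1CCCCO1)[C@@H](OC(=O)[C@@]1(C)O[C@@H]1C)/C(C)=C\CC=O
F6 | step 17 | 3-O-deacetyl 8-O-tetrahydropyranyl derivative of 30 | C=C1C(=O)O[C@H]2/C=C(/C)[C@@H](O)C/C=C(/C)[C@H](OC(=O)[C@@]3(C)O[C@@H]3C)[C@@H](OC3CCCCO3)[C@@H]12
F7 | step 12 | mixture of 21 and its C8 epimer (8RS) | CC(C)(C)[Si](C)(C)OC/C=C(/C)C(O)C/C=C(/C)[C@H](OC(=O)[C@@]1(C)O[C@@H]1C)[C@@H](OC1CCCCO1)C=C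
F8 | step 12 | (3S,4S,5Z,9Z)-11-[(tert-butyldimethylsilyl)oxy]-5,9-dimethyl-8-oxo-3-(tetrahydro-2H-pyran-2-yloxy)undeca-1,5,9-trien-4-yl (2S,3R)-2,3-dimethyloxirane-2-carboxylate | CC(C)(C)[Si](C)(C)OC/C=C(/C)C(=O)C/C=C(/C)[C@H](OC(=O)[C@@]1(C)O[C@@H]1C)[C@@H](OC1CCCCO1)C=C
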